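## Analysis of the target

Target 17 is the 3',4'-bis(hydrogen sulfate) of quercetin: a 3-hydroxy-2-aryl-4H-chromen-4-one with free hydroxyls at C3, C5 and C7 and sulfate monoesters on both oxygens of the ring B catechol. Ring A (benzo) is fused to ring C (the pyranone), and ring B hangs from C2. There is no stereocentre, so the problem is one of regiochemistry. Five oxygens of similar character must end in two states, three free and two sulfated, so the ring B oxygens must stay distinguishable from O3, O5 and O7 to the end. The aryl sulfates are the sensitive groups: they hydrolyse in acid (the free acid form catalyses its own hydrolysis), they make the molecule a water-soluble dianion, and the second sulfation next to the first is slowed by charge and crowding. The chromone itself is opened at C2 by hard nucleophiles, and a free catechol oxidises in basic, aerated media. The strategy rests on one feature: the C4 carbonyl lies between C4a of ring A and the C3=C2–aryl unit, and O1 sits on C8a, ortho to C4a. Ring C is therefore a 2-iodophenol (C4a, C8a, O1), one molecule of carbon monoxide (C4) and an arylacetylene (C3, C2, ring B).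

## Retrosynthetic reasoning

Target 17 to salt 15. The free acid is taken back to its bis(triethylammonium) salt, and the three free hydroxyls to benzyl ethers. The O–benzyl bonds are cut last because hydrogenolysis is neutral and leaves sulfate monoester anions alone. The proton exchange is the very last operation because the acid form is the least stable species of the route.

Salt 15 to catechol 14. Both S–O bonds are cut. In 14 the only free hydroxyls are the two on ring B, so the protecting-group pattern alone fixes where an amine–sulfur trioxide complex reacts. The forward step must drive two adjacent sulfations to completion.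

Catechol 14 to ketal 13. The two C–O bonds of the diphenylmethylene ketal are cut. The ketal ionises in hot aqueous acid through a diaryl carbenium ion that a benzyl ether cannot match, so ring B is unmasked while O3, O5 and O7 stay benzylated. This is the one point where the two sets of oxygens are told apart.

Tribenzyl ether 13 to flavonol 12. The O3–benzyl bond is cut. O3 must be capped before the catechol is freed, because a free 3-hydroxyl would also be sulfated. Benzyl is chosen so that O3, O5 and O7 are released together.

Flavonol 12 to flavone 10. The C3–O bond is cut. A terminal alkyne can deliver C3 only as C–H, so the oxygen is added after ring closure. A neutral dioxirane epoxidises the C2=C3 bond to epoxide 11, and acid isomerises 11 to the enol 12. The 5-O-benzyl group helps, since a chelated 5-hydroxyl would deactivate the double bond.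

Flavone 10 to iodophenol 6, carbon monoxide 7 and alkyne 4. This is the key disconnection: C4a–C4, C4–C3 and O1–C2 are cut in one operation. Cutting here removes all of ring C and leaves two aromatic pieces that already carry every oxygen of rings A and B, each in the protecting group the endgame needs (benzyl on ring A, ketal on ring B). No other cut through ring C gives two pieces of such equal size with the oxygen pattern complete. The forward reaction must join the aryl iodide, CO and the alkyne to ynone 8 and then close the six-membered ring through enaminone 9, not the five-membered aurone ring.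

Iodophenol 6 to phenol 5. The C2–I bond is cut. Phenol 5 is a stock compound. Benzylating the parent triphenol directly is avoided, because it gives C-benzylation and statistical mixtures. The forward iodination must go ortho to the free hydroxyl (C2 or C6, equivalent) and not to C4 between the two benzyloxy groups.

Alkyne 4 to aldehyde 3, and 3 to catechol aldehyde 1 and dichloride 2. The alkyne carbon is removed by one-carbon homologation of the aldehyde with a diazophosphonate reagent. The ketal is then cut back to 1 and 2. Ring B thus comes from a stock aldehyde in two steps, with the catechol protected from the first step.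

## Alternatives that were turned down

Alternative 1: Ring A is opened at the bond from C4a to an oxygen-bearing neighbour (C5 or C8a, identical by symmetry). This leads to the open-chain cinnamoyl triketide A2, methyl (E)-9-(2,2-diphenyl-1,3-benzodioxol-5-yl)-3,5,7-trioxonon-8-enoate. In the forward key step the C6 enolate of A2 attacks the ester carbonyl in a Claisen cyclisation, and enolisation gives the chalcone A1, (E)-3-(2,2-diphenyl-1,3-benzodioxol-5-yl)-1-(2,4,6-trihydroxyphenyl)prop-2-en-1-one.
- For it: it copies the biosynthesis, ring A emerges with its 1,3,5-oxygen pattern and no protecting groups, and no transition metal or pressurised gas is needed. On these points it is stronger than the chosen route.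
- Against it: A2 has three enolisable methylenes and four carbonyls. Without an enzyme nothing chooses the C6-to-C1 Claisen mode over the C2-to-C7 aldol mode, lactonisation to a hydroxypyranone or conjugate addition to the enone. A2 must also be built by iterative enolate acylations.
- Against it: A1 is still far from the flavonol. Ring C has to be closed oxidatively and C3 hydroxylated, and 2'-hydroxychalcones with a 6'-oxygen tend to give aurones under alkaline peroxide. The three ring A hydroxyls would then have to be benzylated before sulfation anyway.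
- Comparison: this route spends its key step making ring A, which the chosen route takes from the shelf as 5, and it leaves ring C to extra steps. It is longer overall.

Alternative 2: Ring A is removed completely, back to the pyranonyl diazoketone A4, 2-diazo-1-[5-(benzyloxy)-6-(2,2-diphenyl-1,3-benzodioxol-5-yl)-4-oxo-4H-pyran-2-yl]ethan-1-one, and the siloxyalkyne A5, (triisopropylsilyloxy)ethyne. In the forward key step a Wolff rearrangement of A4 gives a vinylketene. This adds to A5 in a [2+2] cycloaddition, and the cyclobutenone opens and recloses by 6π electrocyclisation to give A3, 3-(benzyloxy)-2-(2,2-diphenyl-1,3-benzodioxol-5-yl)-5-hydroxy-7-(triisopropylsilyloxy)-4H-chromen-4-one.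
- For it: O3 is in place from the start, which would save the oxidation and benzylation (steps 5 and 6). The regiochemistry of the benzannulation is fixed by the mechanism, no CO is needed, and O5 and O7 come out differentiated.
- Against it: A4 is a fully substituted pyranone whose preparation would take more steps than the whole chosen route to flavone 10. The Wolff step must be run on a cross-conjugated, photoactive pyranone, and A5 is moisture-sensitive.
- Against it: the differentiation of O5 from O7 is wasted, since both end as free hydroxyls.
- Comparison: the chosen route offers ring A from a stock compound and reaches all three key-step components in three steps.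

Alternative 3: C3–C4 and O1–C8a are cut, with fluorine standing in for the ring A oxygens. The pieces are the ketone A7, 2-(benzyloxy)-1-(2,2-diphenyl-1,3-benzodioxol-5-yl)ethan-1-one, and the acid chloride A8, 2,4,6-trifluorobenzoyl chloride. In the forward key step the enolate of A7 is C-acylated by A8, and the diketone enolate oxygen displaces an ortho fluoride to close ring C. The product is A6, 3-(benzyloxy)-2-(2,2-diphenyl-1,3-benzodioxol-5-yl)-5,7-difluoro-4H-chromen-4-one. Displacing both fluorides with benzyl alkoxide would then give 13.
- For it: O3 is built in, there is no metal and no gas, the ring closes in one pot, and the step count to 13 is about equal or slightly lower. On the C3 oxygen it is clearly stronger.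
- Against it: the two fluoride displacements need a strong alkoxide on a chromone whose C2 is also electrophilic, so conjugate addition and ring opening compete. The C5 fluoride is crowded by the peri carbonyl.
- Against it: C-acylation must beat O-acylation of the enolate, and A7 needs its own short synthesis.
- Comparison: the chosen strategy places the ring A oxygens from the start in their final protecting groups, keeps every step after ring closure non-nucleophilic toward the chromone, and confines the risk to one catalytic step.

Key step: step 4

Remark on the chemistry: the target is drawn as the free bis(hydrogen sulfate), so the disulfate is carried as its bis(triethylammonium) salt and protonated only in the final operation, cold, because aryl hydrogen sulfates hydrolyse under their own acidity.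

## Route

Step 1
Reactants: 1 3,4-dihydroxybenzaldehyde; 2 dichlorodiphenylmethane
Product: 3 2,2-diphenyl-1,3-benzodioxole-5-carbaldehyde
Conditions: Ph2CCl2 (1.3 equiv), neat, 170 °C, N2 sweep
Reagents that add atoms: none
Why: Ketalisation of a catechol by a gem-dichloride (two O-alkylations through a diaryl oxocarbenium ion); the five-membered dioxole closes readily, HCl leaves the melt as a gas, and the non-enolisable aldehyde is untouched.

Step 2
Reactants: 3 2,2-diphenyl-1,3-benzodioxole-5-carbaldehyde
Product: 4 5-ethynyl-2,2-diphenyl-1,3-benzodioxole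
Conditions: dimethyl (1-diazo-2-oxopropyl)phosphonate (1.3 equiv), K2CO3 (2 equiv), MeOH/THF, 0 °C to rt
Reagents that add atoms: dimethyl (1-diazo-2-oxopropyl)phosphonate, COP(=O)(OC)C(=[N+]=[N-])C(C)=O
Why: Seyferth–Gilbert homologation in the Ohira–Bestmann form: methoxide deacetylates the reagent, the diazomethylphosphonate anion adds to the aldehyde, and olefination, loss of N2 and a 1,2-hydrogen shift of the alkylidene carbene give the terminal alkyne. The carbonate base leaves the ketal alone.

Step 3
Reactants: 5 3,5-bis(benzyloxy)phenol
Product: 6 3,5-bis(benzyloxy)-2-iodophenol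
Conditions: NIS (1.0 equiv), CH2Cl2, −20 to 0 °C, dark
Reagents that add atoms: N-iodosuccinimide, O=C1CCC(=O)N1I
Why: Electrophilic aromatic iodination of a strongly activated phenol. C2 and C6 are two equivalent sites flanked by OH and one benzyloxy group, whereas C4 is crowded between two benzyloxy groups, and in a non-polar solvent the phenol O–H hydrogen-bonds to the reagent and delivers iodine ortho. One equivalent at low temperature limits di-iodination.

Step 4
Reactants: 6 3,5-bis(benzyloxy)-2-iodophenol; 7 carbon monoxide; 4 5-ethynyl-2,2-diphenyl-1,3-benzodioxole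
Product: 10 5,7-bis(benzyloxy)-2-(2,2-diphenyl-1,3-benzodioxol-5-yl)-4H-chromen-4-one, via o-hydroxyaryl ynone 8 (not isolated), via β-diethylamino enone 9 (not isolated)
Conditions: PdCl2(PPh3)2 (5 mol %), CO (20 bar), Et2NH, 120 °C, autoclave, no copper
Reagents that add atoms: none
Why: PdCl2(PPh3)2 is reduced in the amine to zerovalent palladium, which inserts into the C–I bond of 6; CO (7) then inserts to give an aroyl complex of divalent palladium, the amine-deprotonated alkyne 4 displaces iodide, and reductive elimination forms C4a–C4 and C4–C3 in ynone 8. Diethylamine adds to the β-carbon of 8 to give enaminone 9, and the ortho phenol attacks the same carbon and expels the amine, forming O1–C2. The closest known reaction type is the palladium-catalysed carbonylative Sonogashira coupling of 2-iodophenols with terminal arylacetylenes in a secondary amine, which gives flavones in one pot. Ring C closes in the 6-endo mode (6-endo-trig addition–elimination on 9, equivalent overall to 6-endo-dig hydroalkoxylation of 8). No stereocentre is formed. CO insertion must outrun direct aryl–alkynyl coupling, which would end in a 2-arylbenzofuran; the copper-free medium, the CO pressure and the electron-rich aryl group, which migrates readily onto CO, secure this. The 6-endo closure must outrun 5-exo attack at the α-carbon, which would give the aurone; the secondary amine secures this by converting 8 into 9, whose only electrophilic site is the β-carbon. The benzyl ethers and the ketal are inert to the basic, non-reducing medium.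

Step 5
Reactants: 10 5,7-bis(benzyloxy)-2-(2,2-diphenyl-1,3-benzodioxol-5-yl)-4H-chromen-4-one
Product: 12 5,7-bis(benzyloxy)-2-(2,2-diphenyl-1,3-benzodioxol-5-yl)-3-hydroxy-4H-chromen-4-one, via racemic 2,3-epoxyflavanone 11 (not isolated)
Conditions: DMDO (ca. 0.07 M in acetone, 3 equiv), CH2Cl2, 0 °C to rt; then p-TsOH (cat.), CH2Cl2, 0 °C
Reagents that add atoms: dimethyldioxirane, CC1(C)OO1
Why: Dioxirane epoxidation of the flavone C2=C3 bond, which O1 makes enol-ether-like, gives 11 with acetone as the only by-product; brief acid catalysis opens 11 at C2, where the cation is stabilised by O1 and ring B, and loss of H3 gives the 3-hydroxyflavone. The two stereocentres of racemic 11 are destroyed again in the isomerisation, and the 5-O-benzyl group removes the deactivating hydrogen bond from a 5-hydroxyl to the C4 carbonyl.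

Step 6
Reactants: 12 5,7-bis(benzyloxy)-2-(2,2-diphenyl-1,3-benzodioxol-5-yl)-3-hydroxy-4H-chromen-4-one
Product: 13 3,5,7-tris(benzyloxy)-2-(2,2-diphenyl-1,3-benzodioxol-5-yl)-4H-chromen-4-one
Conditions: BnBr (1.5 equiv), K2CO3 (2 equiv), DMF, 50 °C
Reagents that add atoms: benzyl bromide, BrCc1ccccc1
Why: Williamson etherification of the acidic 3-hydroxyl, the only free OH in 12. It caps O3 with the same group as O5 and O7, so that only ring B can later be sulfated and all three groups fall in one hydrogenolysis.

Step 7
Reactants: 13 3,5,7-tris(benzyloxy)-2-(2,2-diphenyl-1,3-benzodioxol-5-yl)-4H-chromen-4-one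
Product: 14 3,5,7-tris(benzyloxy)-2-(3,4-dihydroxyphenyl)-4H-chromen-4-one
Conditions: AcOH/H2O (4:1), reflux, N2
Reagents that add atoms: none
Why: Acid hydrolysis of the diphenylmethylene ketal through the aryloxy-stabilised diphenylcarbenium ion, which forms far more easily than a benzyl cation from the ethers. Hot aqueous acetic acid should therefore free the catechol and leave the three benzyl ethers in place.

Step 8
Reactants: 14 3,5,7-tris(benzyloxy)-2-(3,4-dihydroxyphenyl)-4H-chromen-4-one
Product: 15 bis(triethylammonium) 4-[3,5,7-tris(benzyloxy)-4-oxo-4H-chromen-2-yl]-1,2-phenylene bis(sulfate)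
Conditions: SO3·NMe3 (8 equiv), Et3N (12 equiv), MeCN, 80 °C, sealed, N2; evaporate from Et3N/MeOH; SiO2 (CH2Cl2/MeOH/Et3N)
Reagents that add atoms: sulfur trioxide–trimethylamine complex, C[N+](C)(C)S(=O)(=O)[O-]; triethylamine, CCN(CC)CC
Why: O-Sulfation of phenols by an amine–sulfur trioxide complex under base; the catechol hydroxyls are the only free OH groups, so the protecting-group pattern fixes the regiochemistry. Excess reagent and heat push the second sulfation past the charge and crowding left by the first, and the triethylammonium counter-ions keep the product soluble enough for chromatography.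

Step 9
Reactants: 15 bis(triethylammonium) 4-[3,5,7-tris(benzyloxy)-4-oxo-4H-chromen-2-yl]-1,2-phenylene bis(sulfate)
Product: 17 4-(3,5,7-trihydroxy-4-oxo-4H-chromen-2-yl)-1,2-phenylene bis(hydrogen sulfate), via debenzylated bis(triethylammonium) disulfate 16 (not isolated)
Conditions: H2 (1 atm), 10% Pd/C, MeOH/THF/H2O, rt; filter; Dowex 50W-X8 (H+ form), H2O, 0 °C; lyophilise
Reagents that add atoms: none
Why: Heterogeneous hydrogenolysis of the three O-benzyl groups; aryl sulfate monoester anions are not reduced by H2 on Pd/C, and the fully substituted C2=C3 bond of the flavonol is inert. A cold sulfonic acid resin then exchanges triethylammonium for protons to give the drawn acid, which is freeze-dried at once.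

## Compound list

1 | 3,4-dihydroxybenzaldehyde | O=Cc1ccc(O)c(O)c1 | starting material
2 | dichlorodiphenylmethane | ClC(Cl)(c1ccccc1)c1ccccc1 | starting material
3 | 2,2-diphenyl-1,3-benzodioxole-5-carbaldehyde | O=Cc1ccc2OC(c3ccccc3)(c3ccccc3)Oc2c1 | intermediate
4 | 5-ethynyl-2,2-diphenyl-1,3-benzodioxole | C#Cc1ccc2OC(c3ccccc3)(c3ccccc3)Oc2c1 | intermediate
5 | 3,5-bis(benzyloxy)phenol | Oc1cc(OCc2ccccc2)cc(OCc2ccccc2)c1 | starting material
6 | 3,5-bis(benzyloxy)-2-iodophenol | Oc1cc(OCc2ccccc2)cc(OCc2ccccc2)c1I | intermediate
7 | carbon monoxide | [C-]#[O+] | starting material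
8 | 1-[2,4-bis(benzyloxy)-6-hydroxyphenyl]-3-(2,2-diphenyl-1,3-benzodioxol-5-yl)prop-2-yn-1-one (not isolated) | O=C(C#Cc1ccc2OC(c3ccccc3)(c3ccccc3)Oc2c1)c1c(O)cc(OCc2ccccc2)cc1OCc1ccccc1 | intermediate
9 | (E)-1-[2,4-bis(benzyloxy)-6-hydroxyphenyl]-3-(diethylamino)-3-(2,2-diphenyl-1,3-benzodioxol-5-yl)prop-2-en-1-one (not isolated; the geometry has no bearing on the closure) | CCN(CC)/C(c1ccc2OC(c3ccccc3)(c3ccccc3)Oc2c1)=C/C(=O)c1c(O)cc(OCc2ccccc2)cc1OCc1ccccc1 | intermediate
10 | 5,7-bis(benzyloxy)-2-(2,2-diphenyl-1,3-benzodioxol-5-yl)-4H-chromen-4-one | O=c1cc(-c2ccc3OC(c4ccccc4)(c4ccccc4)Oc3c2)oc2cc(OCc3ccccc3)cc(OCc3ccccc3)c12 | intermediate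
11 | 5,7-bis(benzyloxy)-2-(2,2-diphenyl-1,3-benzodioxol-5-yl)-2,3-epoxy-2,3-dihydro-4H-chromen-4-one, racemic, cis-fused epoxide (not isolated) | O=C1C2OC2(c2ccc3OC(c4ccccc4)(c4ccccc4)Oc3c2)Oc2cc(OCc3ccccc3)cc(OCc3ccccc3)c12 | intermediate
12 | 5,7-bis(benzyloxy)-2-(2,2-diphenyl-1,3-benzodioxol-5-yl)-3-hydroxy-4H-chromen-4-one | O=c1c(O)c(-c2ccc3OC(c4ccccc4)(c4ccccc4)Oc3c2)oc2cc(OCc3ccccc3)cc(OCc3ccccc3)c12 | intermediate
13 | 3,5,7-tris(benzyloxy)-2-(2,2-diphenyl-1,3-benzodioxol-5-yl)-4H-chromen-4-one | O=c1c(OCc2ccccc2)c(-c2ccc3OC(c4ccccc4)(c4ccccc4)Oc3c2)oc2cc(OCc3ccccc3)cc(OCc3ccccc3)c12 | intermediate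
14 | 3,5,7-tris(benzyloxy)-2-(3,4-dihydroxyphenyl)-4H-chromen-4-one | O=c1c(OCc2ccccc2)c(-c2ccc(O)c(O)c2)oc2cc(OCc3ccccc3)cc(OCc3ccccc3)c12 | intermediate
15 | bis(triethylammonium) 4-[3,5,7-tris(benzyloxy)-4-oxo-4H-chromen-2-yl]-1,2-phenylene bis(sulfate) | O=c1c(OCc2ccccc2)c(-c2ccc(OS(=O)(=O)[O-])c(OS(=O)(=O)[O-])c2)oc2cc(OCc3ccccc3)cc(OCc3ccccc3)c12.CC[NH+](CC)CC.CC[NH+](CC)CC | intermediate
16 | bis(triethylammonium) 4-(3,5,7-trihydroxy-4-oxo-4H-chromen-2-yl)-1,2-phenylene bis(sulfate) (not isolated) | O=c1c(O)c(-c2ccc(OS(=O)(=O)[O-])c(OS(=O)(=O)[O-])c2)oc2cc(O)cc(O)c12.CC[NH+](CC)CC.CC[NH+](CC)CC | intermediate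
17 | 4-(3,5,7-trihydroxy-4-oxo-4H-chromen-2-yl)-1,2-phenylene bis(hydrogen sulfate) (quercetin 3',4'-disulfate; no stereocentre) | O=c1c(O)c(-c2ccc(OS(=O)(=O)O)c(OS(=O)(=O)O)c2)oc2cc(O)cc(O)c12 | target

## Step count and risks

Total step count: 9. Longest linear sequence: 8 steps (steps 1, 2, 4, 5, 6, 7, 8, 9, from aldehyde 1); the ring A branch is one step (step 3) before the key step.

Step 4 (key step).
- What may go wrong: oxidative addition into the electron-rich, doubly ortho-substituted C–I bond may be slow, so the catalyst may decompose before turnover. Diethylamine may capture the aroyl palladium intermediate (aminocarbonylation). Direct coupling without CO followed by cyclisation onto the alkyne would bypass the carbonyl altogether.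
- Fallback: a chalcone route from aldehyde 3 back to flavone 10. Claisen–Schmidt condensation of 3 with the known acetophenone 1-[2,4-bis(benzyloxy)-6-hydroxyphenyl]ethan-1-one F1 (KOH, EtOH/THF) should give the chalcone (E)-1-[2,4-bis(benzyloxy)-6-hydroxyphenyl]-3-(2,2-diphenyl-1,3-benzodioxol-5-yl)prop-2-en-1-one F2. Iodine-catalysed oxidative cyclisation of F2 in DMSO at about 120 °C should then close ring C to 10, and the route continues at step 5.

Step 3.
- What may go wrong: iodination may also occur at C4, para to the hydroxyl, or twice, because all three free positions are activated by three oxygens. The isomeric iodophenols may be hard to separate.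
- Fallback: directed metalation from phenol 5 back to iodophenol 6. Carbamoylation of 5 (NaH, diethylcarbamoyl chloride, THF) gives 3,5-bis(benzyloxy)phenyl diethylcarbamate F3. Lithiation with s-BuLi/TMEDA in THF at −78 °C is directed by the carbamate to the position between the carbamate and a benzyloxy group. An iodine quench gives 3,5-bis(benzyloxy)-2-iodophenyl diethylcarbamate F4, and NaOH in refluxing EtOH removes the carbamate to give 6.

Step 5.
- What may go wrong: epoxidation of the conjugated, electron-poor double bond may be slow, and prolonged exposure to the dioxirane can lead to oxidation of the benzylic C–H bonds. The acid used for the isomerisation can also cause loss of the diphenylmethylene ketal.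
- Fallback: C3 metalation from flavone 10 back to flavonol 12. LDA in THF at −78 °C lithiates C3, and trimethyl borate traps the anion as dimethyl [5,7-bis(benzyloxy)-2-(2,2-diphenyl-1,3-benzodioxol-5-yl)-4-oxo-4H-chromen-3-yl]boronate F5. Oxidation of the C–B bond with H2O2/AcOH gives 12.

Step 8.
- What may go wrong: sulfation may stop after the first sulfate, because the monoanion repels the reagent and crowds the neighbouring hydroxyl. The catechol may oxidise in the basic medium, and the dianionic product may be lost on purification.
- Fallback: masked sulfates from catechol 14 back to salt 15. 2,2,2-Trichloroethyl chlorosulfate with Et3N and DMAP in THF should give the neutral diester 4-[3,5,7-tris(benzyloxy)-4-oxo-4H-chromen-2-yl]-1,2-phenylene bis(2,2,2-trichloroethyl) bis(sulfate) F6, which carries no charge and can be purified on silica. Zinc dust and ammonium formate in MeOH remove both trichloroethyl groups to give bis(ammonium) 4-[3,5,7-tris(benzyloxy)-4-oxo-4H-chromen-2-yl]-1,2-phenylene bis(sulfate) F7. Evaporation of F7 from Et3N/MeOH exchanges the cation and gives 15.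

Step 9.
- What may go wrong: hydrogenolysis of a tribenzylated dianionic salt may stall, through poor mutual solubility of substrate and product or inhibition of the catalyst by the amine. The sulfate esters may also hydrolyse during the acidic ion exchange and drying.
- Fallback: the order of unmasking is reversed, from catechol 14 to target 17. The diester 4-[3,5,7-tris(benzyloxy)-4-oxo-4H-chromen-2-yl]-1,2-phenylene bis(2,2,2-trichloroethyl) bis(sulfate) F6, made as in the fallback for step 8, is debenzylated without hydrogen by BCl3 and pentamethylbenzene in CH2Cl2 at −78 °C. This gives 4-(3,5,7-trihydroxy-4-oxo-4H-chromen-2-yl)-1,2-phenylene bis(2,2,2-trichloroethyl) bis(sulfate) F8. Zinc and ammonium formate in MeOH then release bis(ammonium) 4-(3,5,7-trihydroxy-4-oxo-4H-chromen-2-yl)-1,2-phenylene bis(sulfate) F9, which is a stable storage form. F9 is passed through the cold acid resin only immediately before use to give 17.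

## Further compounds

F1 | step 4 | 1-[2,4-bis(benzyloxy)-6-hydroxyphenyl]ethan-1-one | CC(=O)c1c(O)cc(OCc2ccccc2)cc1OCc1ccccc1
F2 | step 4 | (E)-1-[2,4-bis(benzyloxy)-6-hydroxyphenyl]-3-(2,2-diphenyl-1,3-benzodioxol-5-yl)prop-2-en-1-one | O=C(/C=C/c1ccc2OC(c3ccccc3)(c3ccccc3)Oc2c1)c1c(O)cc(OCc2ccccc2)cc1OCc1ccccc1
F3 | step 3 | 3,5-bis(benzyloxy)phenyl diethylcarbamate | CCN(CC)C(=O)Oc1cc(OCc2ccccc2)cc(OCc2ccccc2)c1
F4 | step 3 | 3,5-bis(benzyloxy)-2-iodophenyl diethylcarbamate | CCN(CC)C(=O)Oc1cc(OCc2ccccc2)cc(OCc2ccccc2)c1I
F5 | step 5 | dimethyl [5,7-bis(benzyloxy)-2-(2,2-diphenyl-1,3-benzodioxol-5-yl)-4-oxo-4H-chromen-3-yl]boronate | COB(OC)c1c(-c2ccc3OC(c4ccccc4)(c4ccccc4)Oc3c2)oc2cc(OCc3ccccc3)cc(OCc3ccccc3)c2c1=O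
F6 | step 8 | 4-[3,5,7-tris(benzyloxy)-4-oxo-4H-chromen-2-yl]-1,2-phenylene bis(2,2,2-trichloroethyl) bis(sulfate) | O=c1c(OCc2ccccc2)c(-c2ccc(OS(=O)(=O)OCC(Cl)(Cl)Cl)c(OS(=O)(=O)OCC(Cl)(Cl)Cl)c2)oc2cc(OCc3ccccc3)cc(OCc3ccccc3)c12
F7 | step 8 | bis(ammonium) 4-[3,5,7-tris(benzyloxy)-4-oxo-4H-chromen-2-yl]-1,2-phenylene bis(sulfate) | O=c1c(OCc2ccccc2)c(-c2ccc(OS(=O)(=O)[O-])c(OS(=O)(=O)[O-])c2)oc2cc(OCc3ccccc3)cc(OCc3ccccc3)c12.[NH4+].[NH4+]
F8 | step 9 | 4-(3,5,7-trihydroxy-4-oxo-4H-chromen-2-yl)-1,2-phenylene bis(2,2,2-trichloroethyl) bis(sulfate) | O=c1c(O)c(-c2ccc(OS(=O)(=O)OCC(Cl)(Cl)Cl)c(OS(=O)(=O)OCC(Cl)(Cl)Cl)c2)oc2cc(O)cc(O)c12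
F9 | step 9 | bis(ammonium) 4-(3,5,7-trihydroxy-4-oxo-4H-chromen-2-yl)-1,2-phenylene bis(sulfate) | O=c1c(O)c(-c2ccc(OS(=O)(=O)[O-])c(OS(=O)(=O)[O-])c2)oc2cc(O)cc(O)c12.[NH4+].[NH4+]
A1 | alternative 1 | (E)-3-(2,2-diphenyl-1,3-benzodioxol-5-yl)-1-(2,4,6-trihydroxyphenyl)prop-2-en-1-one | O=C(/C=C/c1ccc2OC(c3ccccc3)(c3ccccc3)Oc2c1)c1c(O)cc(O)cc1O
A2 | alternative 1 | methyl (E)-9-(2,2-diphenyl-1,3-benzodioxol-5-yl)-3,5,7-trioxonon-8-enoate | COC(=O)CC(=O)CC(=O)CC(=O)/C=C/c1ccc2OC(c3ccccc3)(c3ccccc3)Oc2c1
A3 | alternative 2 | 3-(benzyloxy)-2-(2,2-diphenyl-1,3-benzodioxol-5-yl)-5-hydroxy-7-(triisopropylsilyloxy)-4H-chromen-4-one | O=c1c(OCc2ccccc2)c(-c2ccc3OC(c4ccccc4)(c4ccccc4)Oc3c2)oc2cc(O[Si](C(C)C)(C(C)C)C(C)C)cc(O)c12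
A4 | alternative 2 | 2-diazo-1-[5-(benzyloxy)-6-(2,2-diphenyl-1,3-benzodioxol-5-yl)-4-oxo-4H-pyran-2-yl]ethan-1-one | [N-]=[N+]=CC(=O)c1cc(=O)c(OCc2ccccc2)c(-c2ccc3OC(c4ccccc4)(c4ccccc4)Oc3c2)o1
A5 | alternative 2 | (triisopropylsilyloxy)ethyne | C#CO[Si](C(C)C)(C(C)C)C(C)C
A6 | alternative 3 | 3-(benzyloxy)-2-(2,2-diphenyl-1,3-benzodioxol-5-yl)-5,7-difluoro-4H-chromen-4-one | O=c1c(OCc2ccccc2)c(-c2ccc3OC(c4ccccc4)(c4ccccc4)Oc3c2)oc2cc(F)cc(F)c12
A7 | alternative 3 | 2-(benzyloxy)-1-(2,2-diphenyl-1,3-benzodioxol-5-yl)ethan-1-one | O=C(COCc1ccccc1)c1ccc2OC(c3ccccc3)(c3ccccc3)Oc2c1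
A8 | alternative 3 | 2,4,6-trifluorobenzoyl chloride | O=C(Cl)c1c(F)cc(F)cc1F
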